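**Plan**

- Retrosynthesis: the benzylic C–O bond of the oxolane (ring O to an aryl-bearing ring carbon) is cut first, giving open-chain 1,4-diaryl-1,4-diol 8 that already carries both acetoxymethyl groups. Next the bond between one carbinol carbon and the backbone is cut (aldol of a γ-aryl paraconic acid with the aryl aldehyde), then the paraconic lactone (aryl aldehyde plus succinic anhydride).
- Forward: a temporary γ-lactone ring is made in step 1 and carries the aldol in step 2. Hydride opens it to the chain (step 3), the primary hydroxyls are acetylated (step 4), the oxolane is closed (step 5) and the benzyl ethers are removed (step 6).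
- Enabling feature: oxolane C-2 and C-5 are each bonded to the ring oxygen and to an aryl ring with oxygen para to that carbon. Each ring C–O bond can therefore ionise reversibly to a quinone-methide-like benzylic cation.
- Stereochemistry: only the relative configuration of C-3/C-4 has to be built. The aldol anti to the carboxylate on the lactone sets it (trans on the lactone becomes cis on the oxolane once the lactone is opened).
- C-2 and C-5 are set in step 5, which should funnel all four diol diastereomers into the isomer with each aryl trans to its neighbour. The target is meso, so no absolute control is needed.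

Key step: step 5

Remark: compounds 3 to 6 and 9 are racemic and their SMILES show one enantiomer; centres written without a descriptor are mixtures by design, converged in step 5.

**Step 1**
Reactants: 1 3,4-bis(benzyloxy)benzaldehyde; 2 succinic anhydride
Product: 4 2-[3,4-bis(benzyloxy)phenyl]-5-oxooxolane-3-carboxylic acid (racemic cis/trans mixture), via anhydride aldol adduct 3 (not isolated)
Conditions: ZnCl2 (2.2 equiv), Et3N (2 equiv), CH2Cl2, rt; then aq. HCl
Reagents that add atoms: none
Why: Soft enolisation of the anhydride, aldol addition to the aldehyde and translactonisation of the aldolate onto the distal carbonyl (Perkin-type paraconic acid synthesis) should give the γ-aryl paraconic acid, whose cis/trans ratio is immaterial because the aryl-bearing centre is reset in step 5.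

**Step 2**
Reactants: 4 paraconic acid; 1 3,4-bis(benzyloxy)benzaldehyde
Product: 6 3,4-trans-2-[3,4-bis(benzyloxy)phenyl]-4-{[3,4-bis(benzyloxy)phenyl](hydroxy)methyl}-5-oxooxolane-3-carboxylic acid (mixture at C-2 and at the carbinol carbon), via dilithium dianion 5 (not isolated)
Conditions: LiN(SiMe3)2 (2.2 equiv), THF, −78 °C; then 1 (1.1 equiv), −78 °C; aq. HCl quench at −78 °C
Reagents that add atoms: none
Why: In this lactone enolate aldol addition the carboxylate blocks deprotonation at C-3, so the second equivalent of base forms the lactone enolate at C-4, which should add to the aldehyde anti to the adjacent carboxylate (as in the known α-alkylations of paraconic acid dianions), fixing the relative configuration of the two future acetoxymethyl-bearing carbons.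

**Step 3**
Reactants: 6 aldol acid
Product: 7 (2R*,3S*)-1,4-bis[3,4-bis(benzyloxy)phenyl]-2,3-bis(hydroxymethyl)butane-1,4-diol (mixture of epimers at C-1 and C-4)
Conditions: LiAlH4 (excess), THF, 0 → 50 °C; aq. potassium sodium tartrate work-up
Reagents that add atoms: none
Why: Hydride reduction opens the lactone to the 1,4-diol and reduces the carboxylate to the primary alcohol, the lactone carbonyl being consumed at 0 °C before retro-aldol or epimerisation can intervene, so the backbone configuration should be carried over unchanged.

**Step 4**
Reactants: 7 tetraol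
Product: 8 (2R*,3S*)-2,3-bis(acetoxymethyl)-1,4-bis[3,4-bis(benzyloxy)phenyl]butane-1,4-diol (mixture of epimers at C-1 and C-4)
Conditions: AcCl (2.2 equiv), 2,4,6-collidine, CH2Cl2, −78 °C
Reagents that add atoms: acetyl chloride, CC(=O)Cl
Why: Kinetic acylation with acetyl chloride and a hindered pyridine base at low temperature should select the two unhindered primary hydroxyls over the two secondary benzylic ones, which sit next to a branched carbon (selective primary acetylation).

**Step 5**
Reactants: 8 diol diacetate
Product: 10 [(2R,3S,4R,5S)-2,5-bis[3,4-bis(benzyloxy)phenyl]oxolane-3,4-diyl]bis(methylene) diacetate (meso), via benzylic cation 9 (not isolated)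
Conditions: BF3·OEt2 (0.3 equiv), CH2Cl2, −40 → 0 °C; Et3N quench
Reagents that add atoms: none
Why: The Lewis acid ionises either benzylic hydroxyl of 8 to the para-benzyloxy-stabilised, quinone-methide-like cation 9, and the remaining benzylic hydroxyl captures it, forming the benzylic C–O bond of the oxolane with loss of water. The closest known reaction type is the acid-mediated SN1 cyclodehydration of 1,4-diarylbutane-1,4-diols to 2,5-diaryltetrahydrofuran lignans, together with the acid-induced benzylic epimerisation of such ethers. The oxolane closes in a 5-exo-trig mode, the oxygen attacking the trigonal cationic carbon whose quinoid double bond lies outside the new ring. The new centre forms with the aryl anti to the neighbouring acetoxymethyl group, and because both benzylic C–O bonds of the product stay ionisable, the centre carried in by the nucleophilic carbinol is corrected by ring opening and reclosure, so all four diol diastereomers should drain to the isomer with each aryl trans to its neighbour on the fixed cis-3,4 backbone (2,3-trans, 3,4-cis, 4,5-trans). The step needs O-capture to beat Friedel-Crafts closure by the other electron-rich ring and proton loss from C-3 or C-4, and needs the ring oxygen to come only from a benzylic hydroxyl; fast five-membered O-capture at low temperature with substoichiometric acid should secure the first two, and the acetate caps on both primary oxygens secure the third.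

**Step 6**
Reactants: 10 tetrabenzyl oxolane diacetate
Product: 11 [(2R,3S,4R,5S)-2,5-bis(3,4-dihydroxyphenyl)oxolane-3,4-diyl]bis(methylene) diacetate (meso; target)
Conditions: H2 (1 atm), 10% Pd/C, EtOAc, rt; stopped after uptake of four equivalents
Reagents that add atoms: none
Why: Hydrogenolysis of the four aryl benzyl ethers on palladium is much faster than cleavage of the ring benzylic C–O bonds, so the catechols should be freed with the acetates and all four stereocentres untouched.

**Compound list**

1 | 3,4-bis(benzyloxy)benzaldehyde | O=Cc1ccc(OCc2ccccc2)c(OCc2ccccc2)c1 | starting material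
2 | succinic anhydride | O=C1CCC(=O)O1 | starting material
3 | 3-{[3,4-bis(benzyloxy)phenyl](hydroxy)methyl}oxolane-2,5-dione, the anhydride aldol adduct, present in the flask as its zinc alkoxide | O=C1CC(C(O)c2ccc(OCc3ccccc3)c(OCc3ccccc3)c2)C(=O)O1 | intermediate
4 | 2-[3,4-bis(benzyloxy)phenyl]-5-oxooxolane-3-carboxylic acid, racemic cis/trans mixture | OC(=O)C1CC(=O)OC1c1ccc(OCc2ccccc2)c(OCc2ccccc2)c1 | intermediate
5 | dilithium carboxylate-enolate (dianion) of 4, formed in the flask | [Li+].[Li+].[O-]C(=O)C1C=C([O-])OC1c1ccc(OCc2ccccc2)c(OCc2ccccc2)c1 | intermediate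
6 | 3,4-trans-2-[3,4-bis(benzyloxy)phenyl]-4-{[3,4-bis(benzyloxy)phenyl](hydroxy)methyl}-5-oxooxolane-3-carboxylic acid, mixture at C-2 and the carbinol carbon | OC(=O)[C@@H]1[C@@H](C(O)c2ccc(OCc3ccccc3)c(OCc3ccccc3)c2)C(=O)OC1c1ccc(OCc2ccccc2)c(OCc2ccccc2)c1 | intermediate
7 | (2R*,3S*)-1,4-bis[3,4-bis(benzyloxy)phenyl]-2,3-bis(hydroxymethyl)butane-1,4-diol, mixture at C-1 and C-4 | OC[C@@H](C(O)c1ccc(OCc2ccccc2)c(OCc2ccccc2)c1)[C@H](CO)C(O)c1ccc(OCc2ccccc2)c(OCc2ccccc2)c1 | intermediate
8 | (2R*,3S*)-2,3-bis(acetoxymethyl)-1,4-bis[3,4-bis(benzyloxy)phenyl]butane-1,4-diol, mixture at C-1 and C-4 | CC(=O)OC[C@@H](C(O)c1ccc(OCc2ccccc2)c(OCc2ccccc2)c1)[C@H](COC(C)=O)C(O)c1ccc(OCc2ccccc2)c(OCc2ccccc2)c1 | intermediate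
9 | para-benzyloxy-stabilised benzylic cation from 8, formed in the flask | CC(=O)OC[C@@H]([CH+]c1ccc(OCc2ccccc2)c(OCc2ccccc2)c1)[C@H](COC(C)=O)C(O)c1ccc(OCc2ccccc2)c(OCc2ccccc2)c1 | intermediate
10 | [(2R,3S,4R,5S)-2,5-bis[3,4-bis(benzyloxy)phenyl]oxolane-3,4-diyl]bis(methylene) diacetate, meso | CC(=O)OC[C@@H]1[C@H](COC(C)=O)[C@@H](c2ccc(OCc3ccccc3)c(OCc3ccccc3)c2)O[C@H]1c1ccc(OCc2ccccc2)c(OCc2ccccc2)c1 | intermediate
11 | [(2R,3S,4R,5S)-2,5-bis(3,4-dihydroxyphenyl)oxolane-3,4-diyl]bis(methylene) diacetate, meso | CC(=O)OC[C@@H]1[C@H](COC(C)=O)[C@@H](c2ccc(O)c(O)c2)O[C@H]1c1ccc(O)c(O)c1 | target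

Total step count: 6
Longest linear sequence: 6 steps (1 and 2 → 4 → 6 → 7 → 8 → 10 → 11)

**Steps most likely to fail**

Step 5. The open cation may be diverted into Friedel-Crafts ring closure by the second electron-rich arene, the benzylic centres may not equilibrate fully, or acid may promote acetyl migration so that a primary oxygen becomes the nucleophile. Fallback: ring closure and convergence are separated. Setting out from 8, MsCl (1.2 equiv) and Et3N in CH2Cl2 at −20 → 0 °C should give the benzylic monomesylate F1, which is displaced in the flask by the other benzylic hydroxyl under basic conditions, without free acid. This should give 10 together with the 2-epimeric oxolane F2 (2,3-cis, 3,4-cis, 4,5-trans). The mixture is debenzylated as in step 6 to 11 and the 2-epimeric tetraphenol F3. As a free para-hydroxybenzyl ether, F3 opens to a neutral para-quinone methide far more easily, and should converge on 11 on gentle warming with catalytic acetic acid in acetonitrile. The fallback comes back to the route at 11.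

Step 2. The base may deprotonate next to the carboxylate and open the lactone by β-elimination, the aldolate may revert on warming, or the facial selectivity may be poor. Fallback: the carboxyl group is taken out before the aldol. Setting out from 4, BH3·SMe2 in THF should reduce the acid selectively to the hydroxymethyl lactone F4, and pivaloyl chloride with pyridine gives the pivalate F5. LiN(iPr)2 in THF at −78 °C followed by aldehyde 1 should then give the aldol lactone F6, anti to the pivaloyloxymethyl group (the classical β-substituted butyrolactone enolate aldol). LiAlH4 reduces the lactone and cleaves the pivalate in one operation, and the fallback comes back to the route at 7.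

Step 4. Chemoselectivity may be lost through acetylation of the benzylic hydroxyls or acetyl migration between the 1,3-related oxygens. Fallback: selectivity is made unnecessary. Setting out from 7, Ac2O, pyridine and catalytic DMAP should give the tetraacetate F7. BF3·OEt2 in CH2Cl2 containing one equivalent of water should ionise only the two benzylic acetates; water captures one cation and the resulting benzylic alcohol closes onto the second under the same equilibrating conditions. The fallback comes back to the route at 10.

**Further compounds**

F1 | step 5 | monomesylate of 8 at one benzylic hydroxyl, formed in the flask | CC(=O)OC[C@@H](C(OS(C)(=O)=O)c1ccc(OCc2ccccc2)c(OCc2ccccc2)c1)[C@H](COC(C)=O)C(O)c1ccc(OCc2ccccc2)c(OCc2ccccc2)c1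
F2 | step 5 | 2-epimer of 10 (2,3-cis, 3,4-cis, 4,5-trans; racemic) | CC(=O)OC[C@@H]1[C@H](COC(C)=O)[C@@H](c2ccc(OCc3ccccc3)c(OCc3ccccc3)c2)O[C@@H]1c1ccc(OCc2ccccc2)c(OCc2ccccc2)c1
F3 | step 5 | 2-epimer of 11 (2,3-cis, 3,4-cis, 4,5-trans; racemic) | CC(=O)OC[C@@H]1[C@H](COC(C)=O)[C@@H](c2ccc(O)c(O)c2)O[C@@H]1c1ccc(O)c(O)c1
F4 | step 2 | 5-[3,4-bis(benzyloxy)phenyl]-4-(hydroxymethyl)oxolan-2-one, cis/trans mixture | OCC1CC(=O)OC1c1ccc(OCc2ccccc2)c(OCc2ccccc2)c1
F5 | step 2 | {2-[3,4-bis(benzyloxy)phenyl]-5-oxooxolan-3-yl}methyl pivalate, cis/trans mixture | CC(C)(C)C(=O)OCC1CC(=O)OC1c1ccc(OCc2ccccc2)c(OCc2ccccc2)c1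
F6 | step 2 | 3,4-trans-{2-[3,4-bis(benzyloxy)phenyl]-4-{[3,4-bis(benzyloxy)phenyl](hydroxy)methyl}-5-oxooxolan-3-yl}methyl pivalate, mixture at C-2 and the carbinol carbon | CC(C)(C)C(=O)OC[C@@H]1[C@@H](C(O)c2ccc(OCc3ccccc3)c(OCc3ccccc3)c2)C(=O)OC1c1ccc(OCc2ccccc2)c(OCc2ccccc2)c1
F7 | step 4 | (2R*,3S*)-2,3-bis(acetoxymethyl)-1,4-bis[3,4-bis(benzyloxy)phenyl]butane-1,4-diyl diacetate, mixture at C-1 and C-4 | CC(=O)OC[C@@H](C(OC(C)=O)c1ccc(OCc2ccccc2)c(OCc2ccccc2)c1)[C@H](COC(C)=O)C(OC(C)=O)c1ccc(OCc2ccccc2)c(OCc2ccccc2)c1
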